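Positions follow isochroman-1-one numbering: C1 (C=O), O2, C3, C4, C4a, C5–C8, C8a. The side chain is C1'–C17'.

## Analysis of the target

The target 14 is a 3,4-dihydroisocoumarin. A benzenoid ring A (C4a, C5, C6, C7, C8, C8a) is fused to a δ-lactone ring B (C1, O2, C3, C4, C4a, C8a), and C3 carries an unbranched (1'E,3'E)-heptadeca-1',3'-dienyl chain. Ring A has three contiguous substituents (phenol on C8, lactone carbonyl on C8a, C4 methylene on C4a) followed by three contiguous unsubstituted CH groups (C5, C6, C7). The string C8(OH)–C7H–C6H–C5H matches, atom for atom, the diene C3(OH)–C4H–C5H–C6H of 3-hydroxy-2H-pyran-2-one (11). The remaining pair C8a/C4a, one carbon bearing a carboxyl and the other a CH2, is the triple bond of a 2-ynoate, and the route is built on this match.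

There is one stereocenter, C3, of R configuration (O2 > C1' > C4 > H), so only absolute configuration has to be controlled. C3 is at once the alkyl-oxygen carbon of the lactone, dienylic and homobenzylic. The C3–O2 bond therefore ionises easily to a pentadienyl cation with Brønsted or Lewis acids and to a pentadienyl complex with zerovalent palladium, while base removes a benzylic C4 proton and expels the carboxylate to give a ring-opened triene acid. The E,E-diene is also open to oxidants, electrophiles, dienophiles and radical E/Z isomerisation.

The difficulty is compatibility rather than size. The usual tools of salicylate chemistry (strong-base lateral metalation, boron trihalide O-demethylation, palladium coupling) all endanger this dienylic lactone, and C3 must be set and carried as one enantiomer.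

## Retrosynthetic reasoning

**Bond C1–O2 (ring B), 14 ⇒ 13.** The lactone is cut at the acyl–oxygen bond and not at C3–O2, because any forward reaction that makes C3–O2 risks the pentadienyl cation and the loss of configuration. The precursor is hydroxy ester 13. The forward reaction is a neutral 6-exo-trig transesterification that needs no reagent, so it can ride on the step before it.

**Bonds C8–C8a and C4a–C5 (ring A), 13 ⇒ 12 ⇒ 10 + 11.**
- The arene is not bought; it is made. Cutting these two bonds splits ring A into the four-carbon diene of pyrone 11 (which becomes C8, C7, C6, C5, with the phenol oxygen already in place) and the triple bond of the acyclic ynoate 10 (which becomes C8a and C4a).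
- The cut is placed here because it is the only pair of bonds that leaves both ortho substituents on one two-carbon unit and the free phenol on the other.
- No phenol protecting group, no lateral metalation and no demethylation ever meet the dienylic C3–O bond.
- The forward reaction must add the diene of 11 across the ynoate with the ester carbon next to the hydroxyl-bearing carbon. It must also lose the lactone bridge of 12 by decarboxylative cycloreversion and leave the side-chain diene untouched.
- The precursor 10 has no ring at all, whereas the product has both rings.

**Bond C1–C8a, 10 ⇒ 9 ⇒ 8.** The ester carbon is removed from the alkyne terminus. This leaves terminal alkyne 8, whose only acidic C–H is exactly where the carbon must go. The forward sequence is a one-carbon carboxylation of the doubly deprotonated alcohol to acid 9 and a mild O-methylation to 10, without a protecting group.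

**Bond C3–C4 and the stereocenter, 8 ⇒ 7 ⇒ 5 + 6.** The bond between the carbinol carbon and its propargylic CH2 is cut, which gives achiral dienal 5 and the three-carbon allenylboron reagent 6. This places the only stereocenter in a catalytic enantioselective carbonyl addition through a closed six-membered transition state. It is done on the simplest possible substrate and before any sensitive ester is present. The forward reaction must attack the Re face of 5 and deliver the propargyl, not the allenyl, isomer; borate 7 is hydrolysed at work-up.

**Bond C3'=C4', 5 ⇒ 4 ⇒ 3 ⇒ 1 + 2.** The distal double bond of the diene is cut by a vinylogous olefination. This pairs the saturated C14 aldehyde 1 with the four-carbon phosphonate 2, which already contains the proximal E double bond. Ester 3 is then adjusted to the aldehyde level through alcohol 4, a stage at which geometric purity can be raised by crystallisation.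

## Alternatives that were turned down

**Alternative 1:** (the textbook route) cut C3–C4 next to a purchased arene.
- Forward key step: ethyl 2-methoxy-6-methylbenzoate A1 is deprotonated at the methyl group with a lithium amide. The benzylic anion adds to dienal 5 and the alkoxide closes ring B in the flask, giving racemic 8-methoxy-3-[(1E,3E)-heptadeca-1,3-dien-1-yl]isochroman-1-one A2. O-demethylation follows.
- No element in the transition state controls C3, so A2 is racemic and a resolution or an oxidation/asymmetric reduction detour must be added.
- The soft benzylic anion can also add to 5 in the 1,4 or 1,6 sense.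
- The excess strong base is exactly what opens ring B by elimination across C3–C4.
- The closing demethylation needs a boron or aluminium halide that coordinates the lactone and ionises the dienylic C3–O2 bond.

**Alternative 2:** cut C4–C4a together with C1–O2.
- Forward key step: carboxylate-directed ortho C–H alkylation of 2-methoxybenzoic acid A3 with (2S)-2-[(1E,3E)-heptadeca-1,3-dien-1-yl]oxirane A4 under Pd(OAc)2 catalysis. The palladacycle opens the epoxide at its CH2 terminus and the alkoxide lactonises.
- On paper this closes ring B in one operation with retention at the carbinol carbon.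
- A4 is a dienyl epoxide, however. Lewis-acidic divalent palladium, and any zerovalent palladium formed, open it at the allylic carbon or in a conjugate sense through a pentadienyl complex, which destroys both regiochemistry and configuration.
- A4 as a single enantiomer is itself not a short target.
- The way round uses an epoxide that carries a masked aldehyde in place of the diene. It leads to (3R)-8-methoxy-1-oxoisochromane-3-carbaldehyde A5, whose C3–H is α to both a formyl and an acyloxy group and epimerises readily.
- An E,E-selective olefination and the same harmful demethylation would still follow, so the steps after the key step outweigh its gain.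

**Alternative 3:** cut C2'–C3', the sp2–sp2 bond in the middle of the diene.
- Forward key step: Suzuki–Miyaura coupling of (3R)-8-hydroxy-3-[(E)-2-iodoethenyl]isochroman-1-one A6 with (E)-pentadec-1-en-1-ylboronic acid A7.
- The cut is convergent for the chain but leaves rings A and B and the stereocenter unsolved inside A6. That fragment would need an aldehyde of the A5 type and an iodo-olefination, so it is longer than the whole present route.
- A6 is an allylic carboxylate and its coupling product a dienylic one. Both compete with the C–I bond for zerovalent palladium by ionisation of C3–O2.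
- The aqueous base of the coupling favours lactone opening and elimination.

Key step: step 7

Assumption: the sense of induction of (R)-TRIP with dienal 5 is taken to be that established for aryl and alkenyl aldehydes (Re-face attack, R alcohol). The configuration would be checked at the stage of 8, and the equally available (S)-acid used if the sense were opposite.

## Route

Step 1
Reactants: 1 tetradecanal; 2 triethyl 4-phosphonocrotonate
Product: 3 ethyl (2E,4E)-octadeca-2,4-dienoate
Conditions: LiN(SiMe3)2, THF, −78 °C to rt
Reagents that add atoms: none
Why: Vinylogous Horner–Wadsworth–Emmons olefination; the stabilised allylic phosphonate anion reacts at the carbon next to phosphorus and reversible addition favours the new E double bond, while the E double bond already present in 2 is retained.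

Step 2
Reactants: 3 ethyl (2E,4E)-octadeca-2,4-dienoate
Product: 4 (2E,4E)-octadeca-2,4-dien-1-ol
Conditions: i-Bu2AlH (2.2 equiv), CH2Cl2, −78 to 0 °C; aq. potassium sodium tartrate
Reagents that add atoms: none
Why: 1,2-Reduction of a conjugated ester with an aluminium hydride, which does not touch the diene; the long-chain alcohol should be a solid, so minor geometric isomers can be removed by recrystallisation.

Step 3
Reactants: 4 (2E,4E)-octadeca-2,4-dien-1-ol
Product: 5 (2E,4E)-octadeca-2,4-dienal
Conditions: activated MnO2, CH2Cl2, rt
Reagents that add atoms: none
Why: Selective heterogeneous oxidation of an allylic (dienylic) alcohol under neutral conditions, which stops at the aldehyde and leaves the E,E geometry intact.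

Step 4
Reactants: 5 (2E,4E)-octadeca-2,4-dienal; 6 allenylboronic acid pinacol ester
Product: 8 (4R,5E,7E)-henicosa-5,7-dien-1-yn-4-ol, via pinacol borate ester 7 (not isolated)
Conditions: (R)-TRIP (10 mol %), 4 Å MS, toluene, −20 °C; aq. NaHCO3
Reagents that add atoms: none
Why: Chiral phosphoric acid catalysed asymmetric propargylation of an aldehyde with an allenylboronate, a reaction type that covers α,β-unsaturated aldehydes; the closed six-membered SE2' transition state gives only the homopropargylic isomer. The acid binds a boronate oxygen and the formyl hydrogen, shields the Si face of 5, and Re-face attack sets C4 as R, the future C3 of the target.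

Step 5
Reactants: 8 (4R,5E,7E)-henicosa-5,7-dien-1-yn-4-ol
Product: 9 (5R,6E,8E)-5-hydroxydocosa-6,8-dien-2-ynoic acid
Conditions: n-BuLi (2.1 equiv), THF, −78 °C; CO2 (dry gas), −78 to 0 °C; ice-cold 0.5 M HCl/Et2O, immediate extraction
Reagents that add atoms: carbon dioxide, O=C=O
Why: Carboxylation of a homopropargylic alcohol after double deprotonation, a classical entry to 5-hydroxy-2-ynoic acids; the acetylide carbon is carboxylated irreversibly whereas carbonate formation at the alkoxide is undone at work-up. The stereocenter is not involved and the cold, brief, biphasic acidification spares the dienylic alcohol.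

Step 6
Reactants: 9 (5R,6E,8E)-5-hydroxydocosa-6,8-dien-2-ynoic acid
Product: 10 methyl (5R,6E,8E)-5-hydroxydocosa-6,8-dien-2-ynoate
Conditions: MeI, KHCO3, DMF, 0 °C to rt
Reagents that add atoms: iodomethane, CI
Why: SN2 O-alkylation of the potassium carboxylate; the weak base neither deprotonates the alcohol nor isomerises the ynoate to an allenoate. A diazoalkane is avoided because it would add to the ynoate as a 1,3-dipole, and acid-catalysed esterification is avoided because of the dienylic alcohol.

Step 7
Reactants: 10 methyl (5R,6E,8E)-5-hydroxydocosa-6,8-dien-2-ynoate; 11 3-hydroxy-2H-pyran-2-one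
Product: 14 (3R)-8-hydroxy-3-[(1E,3E)-heptadeca-1,3-dien-1-yl]isochroman-1-one, via bridged lactone cycloadduct 12 (not isolated), via hydroxy ester 13 (not isolated)
Conditions: 11 (3 equiv), BHT (10 mol %), 4 Å MS, toluene (0.1 M in 10), sealed tube, 135 °C, dark
Reagents that add atoms: none
Why: Diels–Alder/retro-Diels–Alder benzannulation followed by lactonisation: the s-cis-locked diene C3=C4–C5=C6 of 11, raised in energy by its 3-OH donor, adds across C2≡C3 of ynoate 10 to give bridged lactone 12, which expels CO2 by cycloreversion faster than it forms because an arene results, and the side-chain hydroxyl of the resulting 13 then attacks the neighbouring ester with loss of MeOH. The closest known reaction type is the 2-pyrone/alkyne cycloaddition–decarboxylation, established for 3-hydroxy-2-pyrone and acetylenic esters as a salicylate synthesis. Ring A is closed by an intermolecular [4+2] that forms C8–C8a and C4a–C5 (target numbering), and ring B by a 6-exo-trig acyl substitution that forms C1–O2, helped by the phenol–ester hydrogen bond and by uptake of MeOH on the sieves. No stereocenter that survives is created: the two bridgehead centres of 12 vanish with CO2, and C3 keeps the R configuration of step 4 because only the acyl–oxygen bond, never C3–O, is made under neutral conditions. Regioselectivity rests on polarity: the largest HOMO coefficient of 11 lies at C6, vinylogous to the 3-OH, and bonds to the electrophilic β-carbon C3 of 10, so the ester carbon ends next to the phenol, and an O–H···O=C hydrogen bond between 11 and the ester in the transition state points the same way. Chemoselectivity over the side-chain diene rests on four facts: that diene is acyclic, 1,4-dialkylated and without a donor; it must first reach its s-cis form; it cannot reach the ynoate within the molecule because the two-atom link would demand a four-membered ring; and it is outcompeted between molecules by the dilution of 10 and the excess of 11. BHT and darkness guard the E,E geometry against radical isomerisation.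

## Compound list

1 | tetradecanal | CCCCCCCCCCCCCC=O | starting material
2 | triethyl 4-phosphonocrotonate (ethyl (E)-4-(diethoxyphosphoryl)but-2-enoate) | CCOC(=O)/C=C/CP(=O)(OCC)OCC | starting material
3 | ethyl (2E,4E)-octadeca-2,4-dienoate | CCCCCCCCCCCCC/C=C/C=C/C(=O)OCC | intermediate
4 | (2E,4E)-octadeca-2,4-dien-1-ol | CCCCCCCCCCCCC/C=C/C=C/CO | intermediate
5 | (2E,4E)-octadeca-2,4-dienal | CCCCCCCCCCCCC/C=C/C=C/C=O | intermediate
6 | allenylboronic acid pinacol ester (4,4,5,5-tetramethyl-2-(propa-1,2-dien-1-yl)-1,3,2-dioxaborolane) | C=C=CB1OC(C)(C)C(C)(C)O1 | starting material
7 | 2-{[(4R,5E,7E)-henicosa-5,7-dien-1-yn-4-yl]oxy}-4,4,5,5-tetramethyl-1,3,2-dioxaborolane | CCCCCCCCCCCCC/C=C/C=C/[C@H](OB1OC(C)(C)C(C)(C)O1)CC#C | intermediate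
8 | (4R,5E,7E)-henicosa-5,7-dien-1-yn-4-ol | CCCCCCCCCCCCC/C=C/C=C/[C@H](O)CC#C | intermediate
9 | (5R,6E,8E)-5-hydroxydocosa-6,8-dien-2-ynoic acid | CCCCCCCCCCCCC/C=C/C=C/[C@H](O)CC#CC(=O)O | intermediate
10 | methyl (5R,6E,8E)-5-hydroxydocosa-6,8-dien-2-ynoate | CCCCCCCCCCCCC/C=C/C=C/[C@H](O)CC#CC(=O)OC | intermediate
11 | 3-hydroxy-2H-pyran-2-one | O=C1OC=CC=C1O | starting material
12 | methyl 4-hydroxy-7-[(2R,3E,5E)-2-hydroxynonadeca-3,5-dien-1-yl]-3-oxo-2-oxabicyclo[2.2.2]octa-5,7-diene-8-carboxylate (both bridgehead epimers) | OC12C=CC(OC1=O)C(C[C@@H](O)/C=C/C=C/CCCCCCCCCCCCC)=C2C(=O)OC | intermediate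
13 | methyl 2-hydroxy-6-[(2R,3E,5E)-2-hydroxynonadeca-3,5-dien-1-yl]benzoate | COC(=O)c1c(O)cccc1C[C@@H](O)/C=C/C=C/CCCCCCCCCCCCC | intermediate
14 | (3R)-8-hydroxy-3-[(1E,3E)-heptadeca-1,3-dien-1-yl]isochroman-1-one | CCCCCCCCCCCCC/C=C/C=C/[C@H]1Cc2cccc(O)c2C(=O)O1 | target

## Step count and risk

Total step count: 7. Longest linear sequence: 7 steps (1 to 14); compounds 2, 6 and 11 are purchased.

**Step 7 (key step).**
- What may go wrong: the β-alkyl group makes ynoate 10 a sluggish dienophile, and long heating opens side paths. These are intermolecular cycloaddition of the side-chain diene of one molecule onto the ynoate of another, thermal retro-ene fragmentation of the β-hydroxy alkyne unit back towards the dienal, erosion of regioselectivity, and incomplete lactonisation.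
- Fallback (from 10, back to the route at 13): the arene is still built on the ynoate, but from an acyclic vinylketene acetal and with aromatisation by elimination instead of cycloreversion. This diene is more strongly polarised and should react well below the temperature of step 7, with the hydroxyl masked.
- Compound 10 is silylated (TBSCl, imidazole, DMF) to methyl (5R,6E,8E)-5-(tert-butyldimethylsilyloxy)docosa-6,8-dien-2-ynoate F1.
- Methyl crotonate is converted with LiN(i-Pr)2 and TMSCl into 1-methoxy-1-(trimethylsilyloxy)buta-1,3-diene F2.
- F1 and F2 combine in toluene at 90–100 °C, the CH2 terminus of the diene bonding to the β-carbon, to give methyl 2-[(2R,3E,5E)-2-(tert-butyldimethylsilyloxy)nonadeca-3,5-dien-1-yl]-6-methoxy-6-(trimethylsilyloxy)cyclohexa-1,4-diene-1-carboxylate F3.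
- On stirring with moist silica gel, F3 aromatises to methyl 2-[(2R,3E,5E)-2-(tert-butyldimethylsilyloxy)nonadeca-3,5-dien-1-yl]-6-hydroxybenzoate F4.
- Pyridine-buffered HF·pyridine in THF then liberates 13, which lactonises to 14 on gentle warming in toluene.

**Step 4.**
- What may go wrong: poor facial selectivity, because the flat, slender dienal offers the catalyst pocket less steric contrast than an aryl aldehyde. Uncatalysed background addition would dilute the enantiomeric purity further.

**Step 5.**
- What may go wrong: the doubly deprotonated alcohol may be carboxylated incompletely, the lithium alkoxide may fragment by retro-addition on warming, and the strong ynoic acid may catalyse ionisation of its own dienylic alcohol during acidification and concentration.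
- Fallback (from 8, back at 10, bypassing 9 and step 6): the alcohol is masked and the ester is introduced directly.
- Compound 8 is silylated (TESCl, imidazole, CH2Cl2) to (4R,5E,7E)-4-(triethylsilyloxy)henicosa-5,7-dien-1-yne F5.
- Lithiation (n-BuLi, THF, −78 °C) and acylation with methyl chloroformate give methyl (5R,6E,8E)-5-(triethylsilyloxy)docosa-6,8-dien-2-ynoate F6.
- Pyridine-buffered HF·pyridine at 0 °C returns 10.

**Step 1.**
- What may go wrong: incomplete E selectivity at the new double bond and partial reaction of the ambident anion at its γ-carbon. Geometric isomers of such long-chain esters are hard to separate and would be carried into the target.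
- Fallback (from 1, back at 5, bypassing 3 and 4): the diene is built by two successive two-carbon Wittig homologations with the stabilised ylide (triphenylphosphoranylidene)acetaldehyde in warm toluene.
- The first homologation gives (E)-hexadec-2-enal F7 and the second gives 5. Each step forms one E double bond under thermodynamic control and stays at the aldehyde oxidation level.

## Further compounds

F1 | step 7 | methyl (5R,6E,8E)-5-(tert-butyldimethylsilyloxy)docosa-6,8-dien-2-ynoate | CCCCCCCCCCCCC/C=C/C=C/[C@H](O[Si](C)(C)C(C)(C)C)CC#CC(=O)OC
F2 | step 7 | 1-methoxy-1-(trimethylsilyloxy)buta-1,3-diene | C=CC=C(OC)O[Si](C)(C)C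
F3 | step 7 | methyl 2-[(2R,3E,5E)-2-(tert-butyldimethylsilyloxy)nonadeca-3,5-dien-1-yl]-6-methoxy-6-(trimethylsilyloxy)cyclohexa-1,4-diene-1-carboxylate | COC(=O)C1=C(C[C@@H](O[Si](C)(C)C(C)(C)C)/C=C/C=C/CCCCCCCCCCCCC)CC=CC1(OC)O[Si](C)(C)C
F4 | step 7 | methyl 2-[(2R,3E,5E)-2-(tert-butyldimethylsilyloxy)nonadeca-3,5-dien-1-yl]-6-hydroxybenzoate | COC(=O)c1c(O)cccc1C[C@@H](O[Si](C)(C)C(C)(C)C)/C=C/C=C/CCCCCCCCCCCCC
F5 | step 5 | (4R,5E,7E)-4-(triethylsilyloxy)henicosa-5,7-dien-1-yne | CCCCCCCCCCCCC/C=C/C=C/[C@H](O[Si](CC)(CC)CC)CC#C
F6 | step 5 | methyl (5R,6E,8E)-5-(triethylsilyloxy)docosa-6,8-dien-2-ynoate | CCCCCCCCCCCCC/C=C/C=C/[C@H](O[Si](CC)(CC)CC)CC#CC(=O)OC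
F7 | step 1 | (E)-hexadec-2-enal | CCCCCCCCCCCCC/C=C/C=O
A1 | alternative 1 | ethyl 2-methoxy-6-methylbenzoate | CCOC(=O)c1c(C)cccc1OC
A2 | alternative 1 | racemic 8-methoxy-3-[(1E,3E)-heptadeca-1,3-dien-1-yl]isochroman-1-one | CCCCCCCCCCCCC/C=C/C=C/C1Cc2cccc(OC)c2C(=O)O1
A3 | alternative 2 | 2-methoxybenzoic acid | COc1ccccc1C(=O)O
A4 | alternative 2 | (2S)-2-[(1E,3E)-heptadeca-1,3-dien-1-yl]oxirane | CCCCCCCCCCCCC/C=C/C=C/[C@H]1CO1
A5 | alternative 2 | (3R)-8-methoxy-1-oxoisochromane-3-carbaldehyde | O=C[C@H]1Cc2cccc(OC)c2C(=O)O1
A6 | alternative 3 | (3R)-8-hydroxy-3-[(E)-2-iodoethenyl]isochroman-1-one | I/C=C/[C@H]1Cc2cccc(O)c2C(=O)O1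
A7 | alternative 3 | (E)-pentadec-1-en-1-ylboronic acid | CCCCCCCCCCCCC/C=C/B(O)O
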